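**Strategy.** The C40 polyene is cut at the C14–C15 single bond, where the trisubstituted C13=C14 alkene (bearing the C20 methyl, ε-ring half) meets the central C15=C15' alkene. The key step forms this bond by one-pot Zr-catalysed methylalumination of a C18 terminal trienyne (C13≡C14, C20 still absent) and Pd/Zn-catalysed alkenyl–alkenyl Negishi coupling with a C21 (E)-bromohexaene. One operation installs C20, sets the E geometry of C13=C14 and unites the two halves. Both halves grow from (R)-α-ionone and (E)-geranylacetone by the same alkyne/methylalumination/(E)-BrCH=CHI logic, so every trisubstituted chain alkene arises by syn-carbometalation; the C6 stereocentre is carried from (R)-α-ionone.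

Key step: step 7

Numbering: carotenoid locants are used. The cyclohexene (ε) ring is C1–C6 with the stereocentre at C6, its chain is C7–C15 with methyls C19 on C9 and C20 on C13, and the acyclic half carries primed locants C15'–C1'.

Assumption: (R)-(+)-α-ionone is bought as a single enantiomer and geranylacetone as the pure 5E isomer.

**Step 1**
Reactants: 1 acetylene
Product: 2 (E)-1-bromo-2-iodoethene
Conditions: IBr (1 equiv), 48% aq HBr, 0 °C, acetylene bubbled through; distillation
Reagents that add atoms: iodine monobromide, BrI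
Why: Electrophilic anti-addition of I–Br to the alkyne through a bridged iodonium ion should give the E-dihaloethene, whose C–I bond later couples before its C–Br bond.

**Step 2**
Reactants: 3 (R)-α-ionone
Product: 5 (6R)-6-[(1E)-but-1-en-3-yn-1-yl]-1,5,5-trimethylcyclohex-1-ene (ring enyne), via dienyl phosphate 4 (not isolated)
Conditions: LDA (1.05 equiv), THF, −78 °C; ClP(O)(OEt)2 (1.1 equiv), −78 → 23 °C; cannulated into LDA (2.3 equiv), THF, −78 → 23 °C; aq NH4Cl
Reagents that add atoms: none
Why: In this methyl ketone-to-terminal alkyne conversion by enol phosphate elimination, kinetic α'-enolisation of the enone, O-phosphorylation and base-induced β-elimination of diethyl phosphate should give the enyne, the hindered doubly allylic C6–H being removed more slowly than the methyl, vinyl and acetylenic hydrogens, so the stereocentre should survive.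

**Step 3**
Reactants: 5 ring enyne; 2 (E)-1-bromo-2-iodoethene
Product: 8 (6R)-1,5,5-trimethyl-6-[(1E,3E,5E)-3-methylocta-1,3,5-trien-7-yn-1-yl]cyclohex-1-ene (ring trienyne), via dienylalane 6 (not isolated), via bromotriene 7 (not isolated)
Conditions: Me3Al (2 equiv), Cp2ZrCl2 (0.25 equiv), ClCH2CH2Cl, 23 °C; volatiles removed in vacuo; THF, added to 2 (1.3 equiv), Pd2(dba)3 (2.5 mol %), tri(2-furyl)phosphine (10 mol %), ZnCl2 (0.3 equiv), 0 → 23 °C; then HC≡CZnBr (3 equiv, from HC≡CMgBr and ZnBr2), 23 → 45 °C, dark
Reagents that add atoms: trimethylaluminium, C[Al](C)C; ethynylmagnesium bromide, C#C[Mg]Br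
Why: Zr-catalysed syn-methylalumination of the terminal enyne (Negishi carboalumination) should place the methyl on C9 and aluminium on C10 with E geometry, after which two sequential Negishi couplings, first at the C–I bond of 2 and then of the resulting bromotriene with ethynylzinc bromide, should give the trienyne with retention at every alkene.

**Step 4**
Reactants: 9 (5E)-geranylacetone
Product: 11 (5E)-6,10-dimethylundeca-5,9-dien-1-yne, via trienyl phosphate 10 (not isolated)
Conditions: LDA (1.05 equiv), THF, −78 °C; ClP(O)(OEt)2 (1.1 equiv), −78 → 23 °C; cannulated into LDA (2.3 equiv), THF, −78 → 23 °C; aq NH4Cl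
Reagents that add atoms: none
Why: The same enol phosphate elimination should apply, with kinetic deprotonation by LDA at −78 °C favouring the methyl over the methylene side of the ketone so that the terminal alkyne forms.

**Step 5**
Reactants: 11 (5E)-6,10-dimethylundeca-5,9-dien-1-yne; 2 (E)-1-bromo-2-iodoethene
Product: 14 (3E,5E,9E)-6,10,14-trimethylpentadeca-3,5,9,13-tetraen-1-yne, via trienylalane 12 (not isolated), via bromotetraene 13 (not isolated)
Conditions: Me3Al (2 equiv), Cp2ZrCl2 (0.25 equiv), ClCH2CH2Cl, 23 °C; volatiles removed in vacuo; THF, added to 2 (1.3 equiv), Pd2(dba)3 (2.5 mol %), tri(2-furyl)phosphine (10 mol %), ZnCl2 (0.3 equiv), 0 → 23 °C; then HC≡CZnBr (3 equiv, from HC≡CMgBr and ZnBr2), 23 → 45 °C, dark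
Reagents that add atoms: trimethylaluminium, C[Al](C)C; ethynylmagnesium bromide, C#C[Mg]Br
Why: Negishi carboalumination of the alkyl-substituted terminal alkyne should set the E-C9'=C10' alkene with its C19' methyl, and the iodide-selective alkenyl coupling with 2 followed by alkynyl Negishi coupling should add C11'–C14' with the E-C11'=C12' geometry taken over from 2.

**Step 6**
Reactants: 14 (3E,5E,9E)-6,10,14-trimethylpentadeca-3,5,9,13-tetraen-1-yne; 2 (E)-1-bromo-2-iodoethene
Product: 16 (1E,3E,5E,7E,11E)-1-bromo-4,8,12,16-tetramethylheptadeca-1,3,5,7,11,15-hexaene (C21 bromide), via pentaenylalane 15 (not isolated)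
Conditions: Me3Al (2 equiv), Cp2ZrCl2 (0.25 equiv), ClCH2CH2Cl, 23 °C; volatiles removed in vacuo; THF, added slowly to 2 (1.5 equiv), Pd2(dba)3 (2.5 mol %), tri(2-furyl)phosphine (10 mol %), ZnCl2 (0.3 equiv), 0 → 23 °C, dark
Reagents that add atoms: trimethylaluminium, C[Al](C)C
Why: Negishi carboalumination of the conjugated dienyne should set E-C13'=C14' with the C20' methyl, and Negishi coupling at the more reactive C–I bond of excess 2 should leave the C15–Br bond in place on an E-C15=C15' alkene.

**Step 7**
Reactants: 8 ring trienyne; 16 C21 bromide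
Product: 18 α-zeacarotene, (6R)-7',8'-dihydro-ε,ψ-carotene, via tetraenylalane 17 (not isolated)
Conditions: 8 (1.1 equiv), Me3Al (2 equiv), Cp2ZrCl2 (0.25 equiv), ClCH2CH2Cl, 23 °C; volatiles removed in vacuo; THF–DMF, 16 (1.0 equiv), Pd2(dba)3 (2.5 mol %), tri(2-furyl)phosphine (10 mol %), ZnCl2 (0.5 equiv), 23 °C, argon, dark
Reagents that add atoms: trimethylaluminium, C[Al](C)C
Why: Cp2ZrCl2-catalysed methylalumination adds Me–Al syn across the terminal C13≡C14 alkyne of 8 (methyl to internal C13, aluminium to terminal C14) to give the E-alkenylalane 17; after removal of excess Me3Al, transmetalation through ZnCl2, oxidative addition of the C15–Br bond of 16 to zerovalent palladium and reductive elimination form the C14–C15 bond with retention on both alkenes. The closest known reaction type is the one-pot Negishi carboalumination/Pd–Zn alkenyl–alkenyl cross-coupling of terminal enynes with conjugated alkenyl halides. No ring is closed and no stereocentre is created; the existing C6 centre is remote from all reacting sites, and no acid or base able to move the ring alkene is present. The step needs regioselectivity in the carbometalation (secured by the terminal alkyne, aluminium going to the CH terminus), E geometry at C13=C14 (secured by syn addition) and retention of the E-C15=C15' geometry (stereospecific oxidative addition and reductive elimination). Chemoselectivity for the alkyne over the four C=C bonds of 8 rests on the much faster carbometalation of terminal alkynes, and homocoupling should be limited by adding 16 to the preformed alane with exclusion of oxygen and light.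

**Compound list**
1 | acetylene | C#C | starting material
2 | (E)-1-bromo-2-iodoethene | Br/C=C/I | intermediate
3 | (R)-α-ionone, (3E)-4-[(1R)-2,6,6-trimethylcyclohex-2-en-1-yl]but-3-en-2-one | CC(=O)/C=C/[C@H]1C(C)=CCCC1(C)C | starting material
4 | diethyl (3E)-4-[(1R)-2,6,6-trimethylcyclohex-2-en-1-yl]buta-1,3-dien-2-yl phosphate (dienyl phosphate) | C=C(OP(=O)(OCC)OCC)/C=C/[C@H]1C(C)=CCCC1(C)C | intermediate
5 | (6R)-6-[(1E)-but-1-en-3-yn-1-yl]-1,5,5-trimethylcyclohex-1-ene (ring enyne) | C#C/C=C/[C@H]1C(C)=CCCC1(C)C | intermediate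
6 | dimethyl{(1E,3E)-2-methyl-4-[(1R)-2,6,6-trimethylcyclohex-2-en-1-yl]buta-1,3-dien-1-yl}alane (dienylalane) | C[Al](C)/C=C(C)/C=C/[C@H]1C(C)=CCCC1(C)C | intermediate
7 | (6R)-6-[(1E,3E,5E)-6-bromo-3-methylhexa-1,3,5-trien-1-yl]-1,5,5-trimethylcyclohex-1-ene (bromotriene) | Br/C=C/C=C(C)/C=C/[C@H]1C(C)=CCCC1(C)C | intermediate
8 | (6R)-1,5,5-trimethyl-6-[(1E,3E,5E)-3-methylocta-1,3,5-trien-7-yn-1-yl]cyclohex-1-ene (ring trienyne) | C#C/C=C/C=C(C)/C=C/[C@H]1C(C)=CCCC1(C)C | intermediate
9 | (5E)-geranylacetone, (5E)-6,10-dimethylundeca-5,9-dien-2-one | CC(C)=CCC/C(C)=C/CCC(C)=O | starting material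
10 | diethyl (5E)-6,10-dimethylundeca-1,5,9-trien-2-yl phosphate (trienyl phosphate) | CC(C)=CCC/C(C)=C/CCC(=C)OP(=O)(OCC)OCC | intermediate
11 | (5E)-6,10-dimethylundeca-5,9-dien-1-yne | CC(C)=CCC/C(C)=C/CCC#C | intermediate
12 | dimethyl[(1E,5E)-2,6,10-trimethylundeca-1,5,9-trien-1-yl]alane (trienylalane) | CC(C)=CCC/C(C)=C/CC/C(C)=C/[Al](C)C | intermediate
13 | (1E,3E,7E)-1-bromo-4,8,12-trimethyltrideca-1,3,7,11-tetraene (bromotetraene) | CC(C)=CCC/C(C)=C/CC/C(C)=C/C=C/Br | intermediate
14 | (3E,5E,9E)-6,10,14-trimethylpentadeca-3,5,9,13-tetraen-1-yne | CC(C)=CCC/C(C)=C/CC/C(C)=C/C=C/C#C | intermediate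
15 | dimethyl[(1E,3E,5E,9E)-2,6,10,14-tetramethylpentadeca-1,3,5,9,13-pentaen-1-yl]alane (pentaenylalane) | CC(C)=CCC/C(C)=C/CC/C(C)=C/C=C/C(C)=C/[Al](C)C | intermediate
16 | (1E,3E,5E,7E,11E)-1-bromo-4,8,12,16-tetramethylheptadeca-1,3,5,7,11,15-hexaene (C21 bromide) | CC(C)=CCC/C(C)=C/CC/C(C)=C/C=C/C(C)=C/C=C/Br | intermediate
17 | dimethyl{(1E,3E,5E,7E)-2,6-dimethyl-8-[(1R)-2,6,6-trimethylcyclohex-2-en-1-yl]octa-1,3,5,7-tetraen-1-yl}alane (tetraenylalane) | C[Al](C)/C=C(C)/C=C/C=C(C)/C=C/[C@H]1C(C)=CCCC1(C)C | intermediate
18 | α-zeacarotene, (6R)-7',8'-dihydro-ε,ψ-carotene | CC(C)=CCC/C(C)=C/CC/C(C)=C/C=C/C(C)=C/C=C/C=C(C)/C=C/C=C(C)/C=C/[C@H]1C(C)=CCCC1(C)C | target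

**Total step count:** 7. **Longest linear sequence:** 4 steps (steps 4, 5, 6 and 7, from 9).

**Steps most likely to fail**

Step 7. The one-pot union of two labile polyenes may suffer from incomplete or unselective methylalumination of the trienyne, protodemetalation of the alane, homocoupling, or E/Z erosion during a slow coupling. The fallback sets out from 8 and 16, separates the two events and reverses the polarity of the coupling. Methylalumination of 8 as in step 7 and quenching of alane 17 with I2 (THF, −30 °C) should give the isolable (6R)-6-[(1E,3E,5E,7E)-8-iodo-3,7-dimethylocta-1,3,5,7-tetraen-1-yl]-1,5,5-trimethylcyclohex-1-ene F1. Miyaura borylation of 16 (bis(pinacolato)diboron, PdCl2(PPh3)2, PPh3, KOPh, toluene, 50 °C) should give the hexaenyl pinacol boronate F2. Suzuki–Miyaura coupling of F1 with F2 (Pd(PPh3)4, aq KOH, THF, 23 °C, dark) comes back to the route at 18.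

Step 2. Excess amide base may remove the doubly allylic C6–H, which would erode the configuration at C6 or move the ring alkene into conjugation, and the elimination may stop at the enol phosphate. The fallback sets out from 3 and avoids amide bases. Horner–Wadsworth–Emmons reaction with diethyl cyanomethylphosphonate (NaH, THF, 0 → 23 °C; the 9E isomer separated by chromatography) should give the dienenitrile F3. DIBAL-H reduction (toluene, −78 °C; aqueous acid work-up) should give the dienal F4. Takai iodo-olefination (CHI3, CrCl2, THF, 0 °C) should give the iodotriene F5. Negishi coupling of F5 with ethynylzinc bromide (Pd(PPh3)4, THF, 23 °C) comes back to the route at 8, so steps 2 and 3 are both replaced.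

Step 3. The three-component sequence may lose the iodide/bromide discrimination (double coupling of 2), the bromotriene may decompose or pick up a methyl from residual methylaluminium species before the second coupling, and the ethynyl unit may couple at both ends. The fallback sets out from 2 and 5 and attaches the alkyne to the two-carbon unit first. Negishi coupling of 2 with (trimethylsilyl)ethynylzinc bromide (Pd(PPh3)4, THF, 0 °C) should give the purifiable silyl bromoenyne F6. Methylalumination of 5 as in step 3 and Pd/ZnCl2 coupling of alane 6 with F6 should give the silyl trienyne F7. K2CO3 in MeOH (23 °C) removes the silyl group and comes back to the route at 8.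

**Further compounds**
F1 | step 7 | (6R)-6-[(1E,3E,5E,7E)-8-iodo-3,7-dimethylocta-1,3,5,7-tetraen-1-yl]-1,5,5-trimethylcyclohex-1-ene | I/C=C(C)/C=C/C=C(C)/C=C/[C@H]1C(C)=CCCC1(C)C
F2 | step 7 | 4,4,5,5-tetramethyl-2-[(1E,3E,5E,7E,11E)-4,8,12,16-tetramethylheptadeca-1,3,5,7,11,15-hexaen-1-yl]-1,3,2-dioxaborolane | CC(C)=CCC/C(C)=C/CC/C(C)=C/C=C/C(C)=C/C=C/B1OC(C)(C)C(C)(C)O1
F3 | step 2 | (2E,4E)-3-methyl-5-[(1R)-2,6,6-trimethylcyclohex-2-en-1-yl]penta-2,4-dienenitrile | N#C/C=C(C)/C=C/[C@H]1C(C)=CCCC1(C)C
F4 | step 2 | (2E,4E)-3-methyl-5-[(1R)-2,6,6-trimethylcyclohex-2-en-1-yl]penta-2,4-dienal | O=C/C=C(C)/C=C/[C@H]1C(C)=CCCC1(C)C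
F5 | step 2 | (6R)-6-[(1E,3E,5E)-6-iodo-3-methylhexa-1,3,5-trien-1-yl]-1,5,5-trimethylcyclohex-1-ene | I/C=C/C=C(C)/C=C/[C@H]1C(C)=CCCC1(C)C
F6 | step 3 | [(3E)-4-bromobut-3-en-1-yn-1-yl]trimethylsilane | C[Si](C)(C)C#C/C=C/Br
F7 | step 3 | trimethyl{(3E,5E,7E)-6-methyl-8-[(1R)-2,6,6-trimethylcyclohex-2-en-1-yl]octa-3,5,7-trien-1-yn-1-yl}silane | C[Si](C)(C)C#C/C=C/C=C(C)/C=C/[C@H]1C(C)=CCCC1(C)C
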